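(The earlier runs and the new flask were generated by integration for substances that don't exist, and the scatter is random.)

| flask | starting material | catalyst | target | time |
|---|---|---|---|---|
| summer | 0.120 M | 0.00240 M |  |  |
| winter | 0.120 M | 0.00240 M | 0.0360 M |  |
| dusk | 0.180 M | 0.00240 M |  |  |
| noon | 0.120 M | 0.00120 M |  |  |
| autumn | 0.120 M | 0.00240 M |  | 400 s |

- summer run (time / s: [target] / M): 5.7: 0.0069; 17: 0.0166; 33: 0.0295; 52: 0.0426; 75: 0.0564; 100: 0.0665
- winter run (time / s: [target] / M): 5.7: 0.0423; 17: 0.0511; 33: 0.0646; 52: 0.0789; 75: 0.0912; 100: 0.1031
- dusk run (time / s: [target] / M): 5.7: 0.0078; 17: 0.0228; 33: 0.0435; 52: 0.0623; 75: 0.0838; 100: 0.1016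
- noon run (time / s: [target] / M): 5.7: 0.0031; 17: 0.0094; 33: 0.0162; 52: 0.0257; 75: 0.0342; 100: 0.0445

(readings scatter by 6 × 10⁻⁴ M)

- Overall: starting material -> target, with catalyst as catalyst.
- Constant volume, constant temperature.
- An order is taken over about fifteen percent of the charge, up and down.

* reaction order in [starting material] at the outset, round the charge of the summer run, defined at two percent of the starting material turned into target (one fixed amount of target, the same in the runs compared)
* reaction order in [catalyst] at the outset, round the charge of the summer run, defined at two percent of the starting material turned into target
* target in the autumn run at 400 s, as a share of the starting material charged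

**The rule.** In this closed, stirred vessel we follow the fraction of the charge left and not the fraction made. In the summer run 44.6% is left at 100 s, which gives 0.00808 s⁻¹. We call this the fraction-left constant, minus the natural logarithm of the fraction left divided by the time; the usual term is a pseudo-first-order constant. It is a reading, with a scatter of about 1.12 × 10⁻⁴ s⁻¹.

**Main step.** The noon run has half the catalyst and gives 0.00463 s⁻¹. If the catalysed part of the constant follows the catalyst, the summer run's part is 0.00689 s⁻¹. That step alone would leave 6.35% of the autumn charge at 400 s, so 93.6% made.

**Second route.** The remainder, 0.00119 s⁻¹, we read as a route without catalyst. Adding it leaves 3.95%, so 96.1% made. The catalysed share of the constant, 0.853, is our order in catalyst.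

**The rest.** After subtracting its added target, the winter run gives 0.00819 s⁻¹, and the dusk run, with its larger charge, gives 0.00831 s⁻¹. From the dusk and summer constants, both read at 100 s, we read an order in starting material of 1.07. The mean of the summer, winter and dusk constants, 0.00819 s⁻¹, moves our autumn figure to 96.2%.

**The forecast.** The forecast gives 0.85 in starting material, 0.92 in catalyst and 95% for the autumn run, noting that the “early dusk points hint at mild saturation”. Our order in starting material stands above the forecast's, our order in catalyst below it, and our autumn figure above it.

**The result.** The autumn flask gives 96.4% at 400 s. Round the charge of the summer run, the orders at the outset are 1.0 in starting material and 0.89 in catalyst.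

    catalyst + starting material → target + catalyst (3.070 M⁻¹ s⁻¹)
    starting material → target (9.190 × 10⁻⁴ s⁻¹)

At equal target made, the dusk run's rate stood at 1.5 times the summer run's, as large as the ratio of the charges. The summer fraction-left constant, 0.00808 s⁻¹, puts half of the dusk charge left at 85.8 s; the target made in the dusk run came to half of its charge at 83.6 s.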